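## Structural features

Broussoflavonol B (12) is a flavone. Ring A (benzene) is fused to ring C (4-pyranone) through C4a and C8a, and ring B, a 3,4-dihydroxyphenyl group, is bonded to C2 of ring C. Ring A has no hydrogen left: it carries hydroxyls at C5 and C7 and 3-methylbut-2-enyl (prenyl) chains at C6 and C8, while ring C carries the only methylated oxygen of the molecule at C3, next to the C4 carbonyl. There is no stereocentre and no stereogenic double bond (each side-chain alkene ends in two methyl groups), so no stereocentres stand next to each other and nothing stereochemical has to be set. The fragile groups are the two prenyl chains and the catechol of ring B. Each prenyl chain is flanked by ring oxygens (5-OH and 7-OH around C6, 7-OH and O1 around C8), so it can close to a dimethylchroman under acid and is lost to hydrogenation; the catechol is easily oxidised, above all under base in air. The real difficulty is regiochemical and chemoselective: two prenyl chains must sit on defined carbons of a hexasubstituted ring A, and exactly one of five oxygens (O3) must be methylated, without a late step that needs acid or hydrogen. The key step exploits the fact that C4a, C5, C6, C7, C8 and C8a with their substituents form a 2,4-diprenylphloroglucinol unit with a mirror plane through C4a and C7. Its one unsubstituted carbon becomes C4a and its two equivalent neighbours become C5–OH and C8a–O1, so forming C4–C4a and O1–C2 can give only the 6,8-diprenyl pattern, while O3 arrives already methylated on the three-carbon partner.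

## Logic of the disconnections

12 is cut at C4–C4a and O1–C2. This opens ring C and separates ring A, as 4, from a three-carbon unit, 9, that already carries ring B and the methylated O3. The cut removes the only heterocycle and settles both selectivity problems at once: the symmetry of 4 leaves one possible site, and no hydroxyl ever has to be methylated selectively. The forward step must acylate the single ring CH of 4 with the ester carbon of 9 (through 10) and then close 11 through oxygen onto the aryl ketone, without acid, base or metal that would harm the prenyl chains. For that reason the ester of 9 is tert-butyl, which leaves as the alcohol at a much lower temperature than an ethyl ester would. Ring B is left unprotected, because any mask would have to come off after the prenyl chains are in place.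

9 is traced back to 8 by restoring two O–CH2Ph bonds. The catechol must be masked during the enolate chemistry that builds the keto ester. Benzyl ethers are chosen because hydrogenolysis is neutral and leaves the tert-butyl ester alone; the demand is that this is done before any prenyl alkene is in the molecule and that the aryl ketone is not reduced.

8 is cut between the ketone carbon (future C2) and the methoxy-bearing carbon (future C3), giving the aryl ester 6 and the methoxyacetate 7. This crossed Claisen cut turns the whole three-carbon unit into two simple esters and brings in the O3 methyl group from a purchasable reagent. The forward step needs an enolate of 7 that does not self-condense (hence the tert-butyl ester) and an acceptor without α-hydrogens, which 6 is.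

6 is cut at its two O–CH2Ph bonds back to 5, a cheap catechol ester. The only demand is complete twofold etherification without touching the ethyl ester.

4 is cut at its two aryl–CH2 bonds back to 1 and two molecules of 2, passing through the mono-alkylated 3. The cut is made there because all ring carbons of 1 are equivalent and the two remaining ring carbons of 3 are equivalent, so only the number of alkylations, not their site, has to be controlled. The forward step must favour carbon over oxygen alkylation and stop at two chains.

## Other disconnections considered

Alternative 1: The cut takes C4 out as a one-carbon unit by breaking C4a–C4 and C3–C4. That leaves the ring A iodide A2 (the tris-MOM ether of iodinated 4), carbon monoxide A4 and the α-methoxy aryl ketone A3.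
- Forward key step: with Pd(dba)2 (zerovalent palladium) and a wide-bite-angle bisphosphine, oxidative addition into the C–I bond of A2, insertion of A4 and capture of the aroyl-palladium species by the enolate of A3 would give the 1,3-diketone A1. No ring closes; a separate acid step would have to strip five MOM groups and cyclodehydrate to 12.
- In favour: the diketone oxidation level is reached with gentle heating and with every phenol capped, so on thermal stress to the prenyl chains this plan is the better one. Regiochemistry is again fixed by the symmetry of ring A, which is equal to the chosen plan.
- Against: the iodide of A2 sits between two alkoxy groups on a ring with five donor substituents, so oxidative addition and the hindered aroyl transfer should be slow. Direct arylation without A4 and reduction of the C–I bond compete. A1 is more acidic than A3 and can bind palladium as a diketonate. The endgame brings in exactly the acid treatment of prenyl chains next to freshly freed phenols that the chosen route avoids.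
- Comparison: on mechanism it is a metal-catalysed three-component union against a metal-free thermal annulation that forms both ring C bonds in one operation. On step economy, A2 needs iodination and threefold protection of 4, A3 needs its own short sequence, and coupling plus endgame follow, so the route is roughly twice as long.

Alternative 2: The cut is made at the C2''=C3'' double bond of each side chain, leading back to the 6,8-diallyl flavonol ketal A6 and 2-methylbut-2-ene A7.
- Forward key step: two cross-metatheses with second-generation Grubbs catalyst RuCl2(=CHPh)(H2IMes)(PCy3) would give A5, after which the diphenylmethylene ketal has to be removed to reach 12.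
- In favour: allyl chains tolerate heat and acid far better than prenyl chains, so ring C could be built by any classical method and the sensitive trisubstituted alkenes would arrive last. On robustness of the intermediates this plan is the better one. The key step is neutral, which is equal to the chosen plan, and the volatile by-product helps to drive it.
- Against: the ring A problem is not solved. The diallyl pattern still requires twofold C-alkylation of 1 or a double Claisen rearrangement, with the same selectivity questions. Ruthenium hydride species can move an allyl double bond into conjugation and so shorten a chain. Both chains must react completely, or mixed allyl/prenyl material that is hard to separate results. The ketal can only be removed with hot aqueous acid, because hydrogenolysis is excluded by the prenyl alkenes, and this comes at the very end.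
- Comparison: no skeletal ring bond is formed in the key step. Ketal formation, metathesis and deprotection add about three steps to the chosen plan.

Alternative 3: The cut is made at C6–CH2 and C8–CH2, leading back to the 6,8-diiodide A9 and tributyl(3-methylbut-2-enyl)stannane A10.
- Forward key step: a twofold Stille coupling with Pd(PPh3)4 (zerovalent palladium), CuI and CsF would give the tetra-MOM ether A8, and acid would then remove four MOM groups to give 12.
- In favour: the C-alkylation selectivity problem of step 1 disappears, because iodination of a 5,7-dioxygenated flavone can only go to C6 and C8. On that point this plan is the better one, and its regiochemical certainty is equal to that of the chosen plan. The coupling itself is close to neutral.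
- Against: allyl-type stannanes can transfer either terminus, giving prenyl or the 1,1-dimethylallyl isomer. Each iodide lies between two alkoxy groups, so transmetalation is slow and loss of iodine competes, and both positions have to succeed. Two equivalents of organotin must be removed from a polar product. A9 requires a flavonol core with O3 methylated selectively, protection of the chelated 5-OH and a diiodination. The final acid step again meets prenyl chains beside phenols.
- Comparison: the plan is linear and heavy in protecting groups, forms no ring in its key step and is about twice as long; the chosen plan is convergent and uses no protecting group on ring A.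

Key step: step 5

Remark on the chemistry: the ester alkyl group of the keto ester is expelled in the annulation, so it is treated as changeable. tert-Butyl is used because tert-butyl β-keto esters release the acylketene at a markedly lower temperature than ethyl esters, and tert-butyl methoxyacetate (7) is taken to be purchasable. Prenyl means 3-methylbut-2-enyl throughout.

## Route

Step 1
Reactants: 1 phloroglucinol (benzene-1,3,5-triol); 2 prenyl bromide (1-bromo-3-methylbut-2-ene)
Product: 4 2,4-diprenylphloroglucinol, via 2-prenylphloroglucinol 3 (not isolated)
Conditions: 2 (2.0 equiv), 10% aq. KOH, 0 °C → rt, N2; dil. HCl; chromatography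
Reagents that add atoms: none
Why: C-alkylation of an ambident phenolate: in water the oxygens are hydrogen-bonded and the ring of 1 reacts as a vinylogous enolate at carbon with the soft allylic bromide; the two free ring carbons of 3 are equivalent, so the second alkylation can only give 4, which should be separable from under- and over-alkylated material by chromatography.

Step 2
Reactants: 5 ethyl 3,4-dihydroxybenzoate
Product: 6 ethyl 3,4-bis(benzyloxy)benzoate
Conditions: BnBr (2.4 equiv), K2CO3, DMF, 60 °C
Reagents that add atoms: benzyl bromide, BrCc1ccccc1
Why: Williamson ether synthesis; both phenols are deprotonated by K2CO3 in DMF and alkylated by the reactive benzylic bromide, while the ethyl ester is inert under these conditions.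

Step 3
Reactants: 6 ethyl 3,4-bis(benzyloxy)benzoate; 7 tert-butyl methoxyacetate
Product: 8 tert-butyl 3-[3,4-bis(benzyloxy)phenyl]-2-methoxy-3-oxopropanoate
Conditions: 7 (2.2 equiv), LiN(i-Pr)2 (2.3 equiv), THF, −78 °C; then 6 (1.0 equiv), −78 °C → rt; aq. NH4Cl
Reagents that add atoms: none
Why: Crossed Claisen condensation; the preformed lithium enolate of the tert-butyl ester resists self-condensation, 6 has no α-hydrogen, and deprotonation of the product β-keto ester by the second equivalent of enolate drives the acyl transfer; the new α-carbon is a racemic, enolisable centre that becomes sp2 C3 in step 5.

Step 4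
Reactants: 8 tert-butyl 3-[3,4-bis(benzyloxy)phenyl]-2-methoxy-3-oxopropanoate
Product: 9 tert-butyl 3-(3,4-dihydroxyphenyl)-2-methoxy-3-oxopropanoate
Conditions: H2 (1 atm), 10% Pd/C, EtOAc, rt
Reagents that add atoms: none
Why: Hydrogenolysis of aryl benzyl ethers over palladium on carbon in a neutral solvent; the aryl ketone, conjugated to an electron-rich ring, and the tert-butyl ester should be untouched, and the step is placed before any prenyl alkene is present.

Step 5
Reactants: 4 2,4-diprenylphloroglucinol; 9 tert-butyl 3-(3,4-dihydroxyphenyl)-2-methoxy-3-oxopropanoate
Product: 12 broussoflavonol B, via aroylketene 10 (not isolated), via diketone 11 (not isolated)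
Conditions: 4 (1.0 equiv), 9 (1.5 equiv), neat melt, Ar, 150 °C then 185 °C (short); chromatography
Reagents that add atoms: none
Why: On heating, the enol form of 9 expels tert-butanol through a six-membered transition state to give the aroyl(methoxy)ketene 10, which a tert-butyl ester does near 150 °C, well below the temperature an ethyl ester needs. The ketene carbon is attacked by the only ring CH of 4 and tautomerisation gives the 2-hydroxyaryl 1,3-diketone 11, forming C4–C4a; O-acylation of any phenol, including the catechol of 9, gives aryl β-keto esters that revert to 10 at this temperature, so carbon acylation is the irreversible exit. A hydroxyl ortho to the new acyl group then adds to the catechol ketone in a 6-exo-trig closure and the hemiketal loses water, driven by formation of the γ-pyrone, which forms O1–C2 and ring C. The closest known reaction type is the Mentzer pyrone synthesis, the thermal formation of chromones and of 3-substituted flavones from a phenol such as phloroglucinol and a β-keto ester. No stereocentre is formed, and the enolisable α-carbon of 9 ends as sp2 C3. Regioselectivity needs no control, because 4 is mirror-symmetric: the one free carbon is the only site and its two flanking hydroxyls are equivalent, so only the 6,8-diprenyl pattern can result. Chromone rather than 4-arylcoumarin is expected because no acid is present to activate the deactivated, para-hydroxy-conjugated aryl ketone toward ring carbon, whereas the ketene is strongly electrophilic. Heating is kept short, acid-free and under argon to spare the prenyl chains and the catechol.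

## Compound list

1 | phloroglucinol (benzene-1,3,5-triol) | Oc1cc(O)cc(O)c1 | starting material
2 | prenyl bromide (1-bromo-3-methylbut-2-ene) | CC(C)=CCBr | starting material
3 | 2-prenylphloroglucinol [2-(3-methylbut-2-enyl)benzene-1,3,5-triol] | CC(C)=CCc1c(O)cc(O)cc1O | intermediate (not isolated)
4 | 2,4-diprenylphloroglucinol [2,4-bis(3-methylbut-2-enyl)benzene-1,3,5-triol] | Oc1cc(O)c(CC=C(C)C)c(O)c1CC=C(C)C | intermediate
5 | ethyl 3,4-dihydroxybenzoate | CCOC(=O)c1ccc(O)c(O)c1 | starting material
6 | ethyl 3,4-bis(benzyloxy)benzoate | CCOC(=O)c1ccc(OCc2ccccc2)c(OCc2ccccc2)c1 | intermediate
7 | tert-butyl methoxyacetate (tert-butyl 2-methoxyacetate) | COCC(=O)OC(C)(C)C | starting material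
8 | tert-butyl 3-[3,4-bis(benzyloxy)phenyl]-2-methoxy-3-oxopropanoate (racemic at C2) | COC(C(=O)OC(C)(C)C)C(=O)c1ccc(OCc2ccccc2)c(OCc2ccccc2)c1 | intermediate
9 | tert-butyl 3-(3,4-dihydroxyphenyl)-2-methoxy-3-oxopropanoate (racemic at C2) | COC(C(=O)OC(C)(C)C)C(=O)c1ccc(O)c(O)c1 | intermediate
10 | 3-(3,4-dihydroxyphenyl)-2-methoxy-3-oxoprop-1-en-1-one [(3,4-dihydroxybenzoyl)(methoxy)ketene] | COC(=C=O)C(=O)c1ccc(O)c(O)c1 | intermediate (not isolated)
11 | 1-(3,4-dihydroxyphenyl)-2-methoxy-3-[2,4,6-trihydroxy-3,5-bis(3-methylbut-2-enyl)phenyl]propane-1,3-dione (racemic at C2) | COC(C(=O)c1ccc(O)c(O)c1)C(=O)c1c(O)c(CC=C(C)C)c(O)c(CC=C(C)C)c1O | intermediate (not isolated)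
12 | broussoflavonol B [2-(3,4-dihydroxyphenyl)-5,7-dihydroxy-3-methoxy-6,8-bis(3-methylbut-2-enyl)chromen-4-one; no stereocentre] | COc1c(-c2ccc(O)c(O)c2)oc2c(CC=C(C)C)c(O)c(CC=C(C)C)c(O)c2c1=O | target

## Step count and least certain steps

Total steps: 5. Longest linear sequence: 4 steps (5 → 6 → 8 → 9 → 12, steps 2 to 5); step 1 is the second branch.

Step 5 (key step). The most likely failure is thermal ring closure of a prenyl chain onto a neighbouring hydroxyl, or oxidative degradation of the polyphenol melt, before carbon acylation and dehydration are complete; the melt is hot and weakly acidic and each chain lies next to a phenol. The fallback moves the making of the trisubstituted alkenes to after the annulation. Setting out from 1, twofold C-allylation with allyl bromide under the conditions of step 1 would give 2,4-diallylphloroglucinol F1. Fusion of F1 with 9 as in step 5, now with thermally sturdy allyl chains, would give 6,8-diallyl-5,7-dihydroxy-2-(3,4-dihydroxyphenyl)-3-methoxychromen-4-one F2. Twofold cross-metathesis of F2 with 2-methylbut-2-ene A7 and second-generation Grubbs catalyst RuCl2(=CHPh)(H2IMes)(PCy3) in CH2Cl2 at 40 °C then comes back to the route at 12.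

Step 1. The most likely failure is loss of control over the number and site of alkylations: mono-, tri-, geminal and oxygen alkylation compete because each product is as nucleophilic as its precursor, and the electron-rich triol can oxidise during isolation. The fallback places the chains one at a time by directed ortho-metalation. Setting out from 1, MOMCl and i-Pr2NEt in CH2Cl2 would give 1,3,5-tris(methoxymethoxy)benzene F3. Lithiation between two acetal oxygens (n-BuLi, THF, 0 °C) and alkylation with 2 would give 1,3,5-tris(methoxymethoxy)-2-(3-methylbut-2-enyl)benzene F4. A second lithiation at either of the two equivalent remaining positions and alkylation with 2 would give 1,3,5-tris(methoxymethoxy)-2,4-bis(3-methylbut-2-enyl)benzene F5. Dilute HCl in MeOH at rt, stopped as soon as the acetals are gone, would rejoin the route at 4.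

Step 3. The most likely failure is slow acyl transfer to the electron-rich, deactivated ester 6, so that the enolate decays on warming and conversion stalls. The fallback uses a stronger acyl donor. Setting out from 6, saponification (NaOH, aq. EtOH, then acid) would give 3,4-bis(benzyloxy)benzoic acid F6. (COCl)2 with catalytic DMF in CH2Cl2 would give 3,4-bis(benzyloxy)benzoyl chloride F7. Adding F7 to two equivalents of the lithium enolate of 7 in THF at −78 °C would rejoin the route at 8.

Step 4. The most likely failure is over-reduction at the benzylic carbonyl while the second benzyl ether is still being removed, together with air oxidation of the freed catechol during handling. The fallback changes the protecting group so that no hydrogen is needed. Setting out from 5, TBSCl and imidazole in DMF would give ethyl 3,4-bis(tert-butyldimethylsilyloxy)benzoate F8. Condensation with the lithium enolate of 7, kept cold as in step 3, would give tert-butyl 3-[3,4-bis(tert-butyldimethylsilyloxy)phenyl]-2-methoxy-3-oxopropanoate F9. Bu4NF buffered with AcOH in THF at 0 °C would rejoin the route at 9.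

## Further compounds

F1 | step 5 | 2,4-diallylphloroglucinol [2,4-bis(prop-2-enyl)benzene-1,3,5-triol] | Oc1cc(O)c(CC=C)c(O)c1CC=C
F2 | step 5 | 6,8-diallyl-5,7-dihydroxy-2-(3,4-dihydroxyphenyl)-3-methoxychromen-4-one | COc1c(-c2ccc(O)c(O)c2)oc2c(CC=C)c(O)c(CC=C)c(O)c2c1=O
F3 | step 1 | 1,3,5-tris(methoxymethoxy)benzene | COCOc1cc(OCOC)cc(OCOC)c1
F4 | step 1 | 1,3,5-tris(methoxymethoxy)-2-(3-methylbut-2-enyl)benzene | COCOc1cc(OCOC)c(CC=C(C)C)c(OCOC)c1
F5 | step 1 | 1,3,5-tris(methoxymethoxy)-2,4-bis(3-methylbut-2-enyl)benzene | COCOc1cc(OCOC)c(CC=C(C)C)c(OCOC)c1CC=C(C)C
F6 | step 3 | 3,4-bis(benzyloxy)benzoic acid | OC(=O)c1ccc(OCc2ccccc2)c(OCc2ccccc2)c1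
F7 | step 3 | 3,4-bis(benzyloxy)benzoyl chloride | ClC(=O)c1ccc(OCc2ccccc2)c(OCc2ccccc2)c1
F8 | step 4 | ethyl 3,4-bis(tert-butyldimethylsilyloxy)benzoate | CCOC(=O)c1ccc(O[Si](C)(C)C(C)(C)C)c(O[Si](C)(C)C(C)(C)C)c1
F9 | step 4 | tert-butyl 3-[3,4-bis(tert-butyldimethylsilyloxy)phenyl]-2-methoxy-3-oxopropanoate (racemic at C2) | COC(C(=O)OC(C)(C)C)C(=O)c1ccc(O[Si](C)(C)C(C)(C)C)c(O[Si](C)(C)C(C)(C)C)c1
A1 | alternative 1 | 1-[3,4-bis(methoxymethoxy)phenyl]-2-methoxy-3-[2,4,6-tris(methoxymethoxy)-3,5-bis(3-methylbut-2-enyl)phenyl]propane-1,3-dione | COCOc1c(C(=O)C(OC)C(=O)c2ccc(OCOC)c(OCOC)c2)c(OCOC)c(CC=C(C)C)c(OCOC)c1CC=C(C)C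
A2 | alternative 1 | 2-iodo-1,3,5-tris(methoxymethoxy)-4,6-bis(3-methylbut-2-enyl)benzene | COCOc1c(I)c(OCOC)c(CC=C(C)C)c(OCOC)c1CC=C(C)C
A3 | alternative 1 | 1-[3,4-bis(methoxymethoxy)phenyl]-2-methoxyethan-1-one | COCC(=O)c1ccc(OCOC)c(OCOC)c1
A4 | alternative 1 | carbon monoxide | [C-]#[O+]
A5 | alternative 2 | broussoflavonol B 3',4'-diphenylmethylene ketal [2-(2,2-diphenyl-1,3-benzodioxol-5-yl)-5,7-dihydroxy-3-methoxy-6,8-bis(3-methylbut-2-enyl)chromen-4-one] | COc1c(-c2ccc3OC(c4ccccc4)(c4ccccc4)Oc3c2)oc2c(CC=C(C)C)c(O)c(CC=C(C)C)c(O)c2c1=O
A6 | alternative 2 | 6,8-diallyl-2-(2,2-diphenyl-1,3-benzodioxol-5-yl)-5,7-dihydroxy-3-methoxychromen-4-one | COc1c(-c2ccc3OC(c4ccccc4)(c4ccccc4)Oc3c2)oc2c(CC=C)c(O)c(CC=C)c(O)c2c1=O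
A7 | alternative 2 | 2-methylbut-2-ene | CC=C(C)C
A8 | alternative 3 | broussoflavonol B tetra-MOM ether [2-[3,4-bis(methoxymethoxy)phenyl]-3-methoxy-5,7-bis(methoxymethoxy)-6,8-bis(3-methylbut-2-enyl)chromen-4-one] | COc1c(-c2ccc(OCOC)c(OCOC)c2)oc2c(CC=C(C)C)c(OCOC)c(CC=C(C)C)c(OCOC)c2c1=O
A9 | alternative 3 | 2-[3,4-bis(methoxymethoxy)phenyl]-6,8-diiodo-3-methoxy-5,7-bis(methoxymethoxy)chromen-4-one | COc1c(-c2ccc(OCOC)c(OCOC)c2)oc2c(I)c(OCOC)c(I)c(OCOC)c2c1=O
A10 | alternative 3 | tributyl(3-methylbut-2-enyl)stannane | CCCC[Sn](CCCC)(CCCC)CC=C(C)C
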